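The ten-membered carbocycle is disconnected at the C3–C4 single bond (germacrane numbering), where the methylene C3 meets the sp2 carbon C4 of the ring's (4Z)-trisubstituted alkene. One operation, a hydroboration/B-alkyl Suzuki–Miyaura macrocyclisation, forms this bond, closes the ring and transfers the Z geometry stored in an alkenyl iodide; the fused butenolide (C6–C7) and the Z alkene hold both chain ends on one side. The precursor is an acyclic, fully oxygenated butenolide: a (Z)-2-iodopropenyl group on C6 and, on C7, the C8–C3 chain ending in a vinyl group (C2=C3), with both acetates, the C10 methylene and a silylated C1 carbinol in place.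

Key step: step 15

Assumption: germacrane numbering is used throughout (C1 carbinol, C4=C5, C6 lactone CH, C7=C11 butenolide, C8 acetoxy carbon, C10=C14, C12 lactone carbonyl, C13 acetoxymethyl); 1β, 6α, 8α correspond to (1R,6R,8S) in the SMILES, and the facial sense of the two catalyst-controlled additions (steps 3 and 13) is taken from the accepted transition-state models, the antipodal ligand or acid being used if an aldehyde departs from them.

Step 1
Reactants: 1 but-2-yn-1-ol
Product: 3 (Z)-3-iodobut-2-en-1-ol, via cyclic alkenylalanate 2 (not isolated)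
Conditions: NaAlH2(OCH2CH2OCH3)2, THF, 0 °C to rt; then I2, −78 °C to 0 °C
Reagents that add atoms: iodine, [I][I]
Why: Hydroxyl-directed trans-hydroalumination of the propargylic alcohol places aluminium on C3 in a five-membered alkoxyalanate, and iodinolysis with retention should give the Z iodide (hydroalumination–iodination).

Step 2
Reactants: 3 (Z)-3-iodobut-2-en-1-ol
Product: 4 (Z)-3-iodobut-2-enal
Conditions: MnO2, CH2Cl2, rt, dark
Reagents that add atoms: none
Why: Allylic oxidation on MnO2 stops at the enal and, being neutral, should leave the Z iodoalkene unisomerised.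

Step 3
Reactants: 4 (Z)-3-iodobut-2-enal; 5 methyl propiolate
Product: 7 methyl (4R,5Z)-4-hydroxy-6-iodohept-5-en-2-ynoate, via methylzinc acetylide 6 (not isolated)
Conditions: Me2Zn, (S,S)-ProPhenol (10 mol %), toluene, 0 °C
Reagents that add atoms: none
Why: Zinc–ProPhenol asymmetric alkynylation of an enal, in which the dinuclear zinc complex binds aldehyde and acetylide and should deliver the alkyne to the Si face, setting C6 as R under ligand control.

Step 4
Reactants: 7 methyl (4R,5Z)-4-hydroxy-6-iodohept-5-en-2-ynoate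
Product: 9 (5R)-3-(hydroxymethyl)-5-[(Z)-2-iodoprop-1-enyl]-4-vinylfuran-2(5H)-one, via cuprio enoate 8 (not isolated)
Conditions: CH2=CHMgBr, CuBr·SMe2, THF, −78 °C; then CH2O (monomer in THF), −78 to 0 °C; aqueous NH4Cl
Reagents that add atoms: vinylmagnesium bromide, C=C[Mg]Br; formaldehyde, C=O
Why: Tandem conjugate addition–aldol–lactonisation: syn-carbocupration puts the vinyl group on C7 and copper on C11, formaldehyde hydroxymethylates C11, and the C6 alkoxide, now cis to the ester, closes the butenolide without touching C6.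

Step 5
Reactants: 9 (5R)-3-(hydroxymethyl)-5-[(Z)-2-iodoprop-1-enyl]-4-vinylfuran-2(5H)-one
Product: 10 [(5R)-5-[(Z)-2-iodoprop-1-enyl]-2-oxo-4-vinyl-2,5-dihydrofuran-3-yl]methyl acetate
Conditions: Ac2O, pyridine, CH2Cl2, 0 °C
Reagents that add atoms: acetic anhydride, CC(=O)OC(C)=O
Why: O-Acetylation of the primary allylic alcohol installs the C13 acetate and prevents hemiacetal formation with the C8 aldehyde made next.

Step 6
Reactants: 10 [(5R)-5-[(Z)-2-iodoprop-1-enyl]-2-oxo-4-vinyl-2,5-dihydrofuran-3-yl]methyl acetate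
Product: 11 [(5R)-4-formyl-5-[(Z)-2-iodoprop-1-enyl]-2-oxo-2,5-dihydrofuran-3-yl]methyl acetate
Conditions: OsO4 (cat.), NaIO4, 2,6-lutidine, dioxane/H2O, rt
Reagents that add atoms: osmium tetroxide, O=[Os](=O)(=O)=O (oxygen carrier); sodium periodate, [Na+].[O-]I(=O)(=O)=O (terminal oxidant)
Why: Lemieux–Johnson cleavage should take the unhindered monosubstituted vinyl group, because the iodo-substituted alkene and the tetrasubstituted lactone alkene are hindered and electron-poor.

Step 7
Reactants: 5 methyl propiolate; 12 acrolein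
Product: 14 rac-methyl 3-hydroxy-2-methylenepent-4-enoate, via alkenylalane 13 (not isolated)
Conditions: i-Bu2AlH, N-methylmorpholine N-oxide, THF, 0 °C; then acrolein, 0 °C to rt
Reagents that add atoms: none
Why: Vinylalumination: hydroalumination of the propiolate gives the α-aluminoacrylate, which adds 1,2 to acrolein to give the Morita–Baylis–Hillman-type adduct without acrolein self-condensation.

Step 8
Reactants: 14 rac-methyl 3-hydroxy-2-methylenepent-4-enoate
Product: 15 methyl (3R)-3-hydroxy-2-methylenepent-4-enoate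
Conditions: Ti(OiPr)4, D-(−)-diisopropyl tartrate, t-BuOOH (0.6 equiv), 4 Å molecular sieves, CH2Cl2, −20 °C
Reagents that add atoms: none
Why: Sharpless kinetic resolution, in which the D-tartrate catalyst epoxidises the vinyl group of the (S)-carbinol faster while the acrylate alkene is inert, so the (R)-alcohol (future C1) should be recovered.

Step 9
Reactants: 15 methyl (3R)-3-hydroxy-2-methylenepent-4-enoate
Product: 16 methyl (3R)-3-[(tert-butyldimethylsilyl)oxy]-2-methylenepent-4-enoate
Conditions: TBSCl, imidazole, DMF, rt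
Reagents that add atoms: tert-butyldimethylsilyl chloride, CC(C)(C)[Si](C)(C)Cl
Why: Silylation protects the C1 hydroxyl as the one group that must stay masked until after both acetates are in place.

Step 10
Reactants: 16 methyl (3R)-3-[(tert-butyldimethylsilyl)oxy]-2-methylenepent-4-enoate
Product: 17 (3R)-3-[(tert-butyldimethylsilyl)oxy]-2-methylenepent-4-en-1-ol
Conditions: i-Bu2AlH, CH2Cl2, −78 °C
Reagents that add atoms: none
Why: 1,2-Reduction of the α-methylene ester by the aluminium hydride gives the 2-substituted allylic alcohol without touching the silyl ether.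

Step 11
Reactants: 17 (3R)-3-[(tert-butyldimethylsilyl)oxy]-2-methylenepent-4-en-1-ol
Product: 18 (3R)-3-[(tert-butyldimethylsilyl)oxy]-2-methylenepent-4-en-1-yl methyl carbonate
Conditions: ClCO2CH3, pyridine, CH2Cl2, 0 °C
Reagents that add atoms: methyl chloroformate, COC(=O)Cl
Why: Carbonate formation activates the primary allylic oxygen for copper-catalysed borylation.

Step 12
Reactants: 18 (3R)-3-[(tert-butyldimethylsilyl)oxy]-2-methylenepent-4-en-1-yl methyl carbonate
Product: 19 tert-butyldimethyl{[(3R)-4-methylene-5-(4,4,5,5-tetramethyl-1,3,2-dioxaborolan-2-yl)pent-1-en-3-yl]oxy}silane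
Conditions: B2pin2, CuCl (10 mol %), Xantphos (10 mol %), KOtBu (20 mol %), THF, rt
Reagents that add atoms: bis(pinacolato)diboron, CC1(C)OB(OC1(C)C)B1OC(C)(C)C(C)(C)O1
Why: Copper-catalysed γ-selective allylic borylation (SN2′ attack of a boryl copper, then loss of CO2 and methoxide); for this 2-substituted allyl carbonate both regiochemical modes give the same allylboronate.

Step 13
Reactants: 11 [(5R)-4-formyl-5-[(Z)-2-iodoprop-1-enyl]-2-oxo-2,5-dihydrofuran-3-yl]methyl acetate; 19 tert-butyldimethyl{[(3R)-4-methylene-5-(4,4,5,5-tetramethyl-1,3,2-dioxaborolan-2-yl)pent-1-en-3-yl]oxy}silane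
Product: 21 {(5R)-4-[(1S,4R)-4-(tert-butyldimethylsilyloxy)-1-hydroxy-3-methylenehex-5-enyl]-5-[(Z)-2-iodoprop-1-enyl]-2-oxo-2,5-dihydrofuran-3-yl}methyl acetate, via pinacol borate 20 (not isolated)
Conditions: (S)-TRIP phosphoric acid (5 mol %), toluene, −30 °C; aqueous work-up
Reagents that add atoms: none
Why: Chiral phosphoric acid-catalysed allylboration through a closed chair (Zimmerman–Traxler) transition state: the acid activates the boronate, should direct C9 to the Si face of the aldehyde to give 8S under catalyst control, and the allyl transposition creates the C10=C14 methylene.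

Step 14
Reactants: 21 {(5R)-4-[(1S,4R)-4-(tert-butyldimethylsilyloxy)-1-hydroxy-3-methylenehex-5-enyl]-5-[(Z)-2-iodoprop-1-enyl]-2-oxo-2,5-dihydrofuran-3-yl}methyl acetate
Product: 22 {(5R)-4-[(1S,4R)-1-acetoxy-4-(tert-butyldimethylsilyloxy)-3-methylenehex-5-enyl]-5-[(Z)-2-iodoprop-1-enyl]-2-oxo-2,5-dihydrofuran-3-yl}methyl acetate
Conditions: Ac2O, pyridine, DMAP (cat.), CH2Cl2, 0 °C
Reagents that add atoms: acetic anhydride, CC(=O)OC(C)=O
Why: Acetylation of the C8 hydroxyl proceeds with retention, since the C–O bond is not broken.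

Step 15
Reactants: 22 {(5R)-4-[(1S,4R)-1-acetoxy-4-(tert-butyldimethylsilyloxy)-3-methylenehex-5-enyl]-5-[(Z)-2-iodoprop-1-enyl]-2-oxo-2,5-dihydrofuran-3-yl}methyl acetate
Product: 24 (1R,4Z,6R,8S)-8,13-diacetoxy-1-(tert-butyldimethylsilyloxy)germacra-4,7(11),10(14)-trien-12,6-olide, via primary alkylborane 23 (not isolated)
Conditions: (Sia)2BH [bis(3-methylbutan-2-yl)borane, 0.5 M in THF], THF, 0 °C; then slow addition to Pd(dppf)Cl2 (20 mol %), AsPh3, Cs2CO3, DMF/THF/H2O (5 equiv H2O), 40 °C, 2 mM
Reagents that add atoms: none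
Why: The hindered dialkylborane hydroborates the monosubstituted C2=C3 alkene at its terminus, and the primary alkylborane 23 is coupled in the same flask by oxidative addition of zerovalent palladium into the carbon–iodine bond at C4, base-assisted transmetalation of the C3 alkyl group and reductive elimination, which forges C3–C4. The closest known reaction type is the B-alkyl Suzuki–Miyaura macrocyclisation of an ω-boryl alkenyl iodide. The ten-membered carbocycle is closed by intramolecular transmetalation and reductive elimination from an eleven-membered palladacycle, both coupled carbons becoming ring members. No stereocentre is created; the 4Z geometry is carried over from the alkenyl iodide with retention, and C1, C6 and C8 are spectators. The step needs site-selective hydroboration, secured by the steric demand of (Sia)2BH against the 1,1-disubstituted C10=C14 alkene and by the electron-poor character of the lactone and iodoalkene, and it needs cyclisation over oligomerisation, secured by slow addition at high dilution and by the cis disposition of the two chains on the butenolide and on the Z iodoalkene. Oxidative addition into the alkenyl iodide is expected to outpace ionisation of the allylic acetates, and the carbonate base with little water should spare the esters and the C6 hydrogen.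

Step 16
Reactants: 24 (1R,4Z,6R,8S)-8,13-diacetoxy-1-(tert-butyldimethylsilyloxy)germacra-4,7(11),10(14)-trien-12,6-olide
Product: 25 8α,13-diacetoxy-1β-hydroxygermacra-4,7(11),10(14)-trien-6α,12-olide
Conditions: HF·pyridine, pyridine, THF, 0 °C to rt
Reagents that add atoms: none
Why: Fluoride-mediated desilylation under buffered, non-basic conditions should free the C1 hydroxyl without acetate migration or loss of the base-sensitive C6 hydrogen.

Compound list
1 | but-2-yn-1-ol | CC#CCO | starting material
2 | cyclic alkenylalanate: sodium 2,2-bis(2-methoxyethoxy)-3-methyl-2,5-dihydro-1,2-oxaluminol-2-uide | CC1=CCO[Al-]1(OCCOC)OCCOC.[Na+] | intermediate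
3 | (Z)-3-iodobut-2-en-1-ol | OC/C=C(/C)I | intermediate
4 | (Z)-3-iodobut-2-enal | O=C/C=C(/C)I | intermediate
5 | methyl propiolate | C#CC(=O)OC | starting material
6 | methylzinc acetylide: methyl 3-(methylzincio)prop-2-ynoate | C[Zn]C#CC(=O)OC | intermediate
7 | methyl (4R,5Z)-4-hydroxy-6-iodohept-5-en-2-ynoate | COC(=O)C#C[C@H](O)/C=C(/C)I | intermediate
8 | cuprio enoate: methyl (2E,4R,5Z)-4-(bromomagnesiooxy)-2-cuprio-6-iodo-3-vinylhepta-2,5-dienoate (copper cis to the vinyl group, ester cis to the C6 alkoxide) | COC(=O)/C([Cu])=C(/C=C)[C@H](O[Mg]Br)/C=C(/C)I | intermediate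
9 | (5R)-3-(hydroxymethyl)-5-[(Z)-2-iodoprop-1-enyl]-4-vinylfuran-2(5H)-one | OCC1=C(C=C)[C@@H](/C=C(/C)I)OC1=O | intermediate
10 | [(5R)-5-[(Z)-2-iodoprop-1-enyl]-2-oxo-4-vinyl-2,5-dihydrofuran-3-yl]methyl acetate | CC(=O)OCC1=C(C=C)[C@@H](/C=C(/C)I)OC1=O | intermediate
11 | [(5R)-4-formyl-5-[(Z)-2-iodoprop-1-enyl]-2-oxo-2,5-dihydrofuran-3-yl]methyl acetate | CC(=O)OCC1=C(C=O)[C@@H](/C=C(/C)I)OC1=O | intermediate
12 | acrolein (prop-2-enal) | C=CC=O | starting material
13 | alkenylalane: methyl 2-(diisobutylalumanyl)acrylate | C=C(C(=O)OC)[Al](CC(C)C)CC(C)C | intermediate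
14 | rac-methyl 3-hydroxy-2-methylenepent-4-enoate | C=CC(O)C(=C)C(=O)OC | intermediate
15 | methyl (3R)-3-hydroxy-2-methylenepent-4-enoate | C=C[C@@H](O)C(=C)C(=O)OC | intermediate
16 | methyl (3R)-3-[(tert-butyldimethylsilyl)oxy]-2-methylenepent-4-enoate | C=C[C@@H](O[Si](C)(C)C(C)(C)C)C(=C)C(=O)OC | intermediate
17 | (3R)-3-[(tert-butyldimethylsilyl)oxy]-2-methylenepent-4-en-1-ol | C=C[C@@H](O[Si](C)(C)C(C)(C)C)C(=C)CO | intermediate
18 | (3R)-3-[(tert-butyldimethylsilyl)oxy]-2-methylenepent-4-en-1-yl methyl carbonate | C=C[C@@H](O[Si](C)(C)C(C)(C)C)C(=C)COC(=O)OC | intermediate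
19 | tert-butyldimethyl{[(3R)-4-methylene-5-(4,4,5,5-tetramethyl-1,3,2-dioxaborolan-2-yl)pent-1-en-3-yl]oxy}silane | C=C[C@@H](O[Si](C)(C)C(C)(C)C)C(=C)CB1OC(C)(C)C(C)(C)O1 | intermediate
20 | pinacol borate of 21 (boron on the C8 oxygen) | CC(=O)OCC1=C([C@@H](OB2OC(C)(C)C(C)(C)O2)CC(=C)[C@H](O[Si](C)(C)C(C)(C)C)C=C)[C@@H](/C=C(/C)I)OC1=O | intermediate
21 | {(5R)-4-[(1S,4R)-4-(tert-butyldimethylsilyloxy)-1-hydroxy-3-methylenehex-5-enyl]-5-[(Z)-2-iodoprop-1-enyl]-2-oxo-2,5-dihydrofuran-3-yl}methyl acetate | CC(=O)OCC1=C([C@@H](O)CC(=C)[C@H](O[Si](C)(C)C(C)(C)C)C=C)[C@@H](/C=C(/C)I)OC1=O | intermediate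
22 | {(5R)-4-[(1S,4R)-1-acetoxy-4-(tert-butyldimethylsilyloxy)-3-methylenehex-5-enyl]-5-[(Z)-2-iodoprop-1-enyl]-2-oxo-2,5-dihydrofuran-3-yl}methyl acetate | CC(=O)OCC1=C([C@@H](OC(C)=O)CC(=C)[C@H](O[Si](C)(C)C(C)(C)C)C=C)[C@@H](/C=C(/C)I)OC1=O | intermediate
23 | primary alkylborane of 22: bis(3-methylbutan-2-yl)boryl group on C3, C2 and C3 saturated | CC(=O)OCC1=C([C@@H](OC(C)=O)CC(=C)[C@H](O[Si](C)(C)C(C)(C)C)CCB(C(C)C(C)C)C(C)C(C)C)[C@@H](/C=C(/C)I)OC1=O | intermediate
24 | (1R,4Z,6R,8S)-8,13-diacetoxy-1-(tert-butyldimethylsilyloxy)germacra-4,7(11),10(14)-trien-12,6-olide | C=C1C[C@H](OC(C)=O)C2=C(COC(C)=O)C(=O)O[C@@H]2/C=C(/C)CC[C@H]1O[Si](C)(C)C(C)(C)C | intermediate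
25 | 8α,13-diacetoxy-1β-hydroxygermacra-4,7(11),10(14)-trien-6α,12-olide, (1R,4Z,6R,8S) | C=C1C[C@H](OC(C)=O)C2=C(COC(C)=O)C(=O)O[C@@H]2/C=C(/C)CC[C@H]1O | target

Total step count: 16. Longest linear sequence: 10 steps (steps 1–6 or steps 7–12, followed by steps 13–16).

Steps most likely to fail

Step 15. The hydroboration may not discriminate fully between C2=C3 and C10=C14, the borane may attack the lactone carbonyl, and transfer of the primary alkyl group from the hindered borane may be slow enough for protodeboronation, oligomerisation or Heck-type insertion into C10=C14 to compete. The base may also epimerise C6 or hydrolyse an acetate. The fallback sets out from 22 and replaces the organoboron by an organozinc in a stepwise sequence. Hydroboration with (Sia)2BH followed by oxidation with NaBO3·4H2O gives the primary alcohol {(5R)-4-[(1S,4R)-1-acetoxy-4-(tert-butyldimethylsilyloxy)-6-hydroxy-3-methylenehexyl]-5-[(Z)-2-iodoprop-1-enyl]-2-oxo-2,5-dihydrofuran-3-yl}methyl acetate F1. Iodine, PPh3 and imidazole convert it into the primary iodide F2. Zinc dust with LiCl in THF at rt should insert only into the alkyl carbon–iodine bond, and slow addition of the alkylzinc to Pd2(dba)3/SPhos at high dilution closes C3–C4 by intramolecular Negishi coupling, returning to the route at 24.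

Step 4. Capture of the copper intermediate by formaldehyde may be incomplete, giving the protonated lactone without C13; surplus cuprate may add 1,6 to the dienyl lactone, and iodine–copper exchange may erode the alkenyl iodide. The fallback sets out from 7 and replaces the aldol capture by a C-alkylation. After the same carbocupration the mixture is warmed to −20 °C so that lactonisation precedes alkylation, and the α-cuprio lactone is alkylated with (chloromethoxy)triisopropylsilane in THF/DMPU. This gives the silyl ether (5R)-5-[(Z)-2-iodoprop-1-enyl]-3-{[(triisopropylsilyl)oxy]methyl}-4-vinylfuran-2(5H)-one F3. HF·pyridine then frees the primary alcohol, returning to the route at 9.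

Step 13. Facial control on the hindered, conjugated aldehyde may be insufficient if the uncatalysed allylboration competes or if the C6 and C1 centres mismatch the catalyst. The fallback sets out from 11 and 19 and moves the stereocontrol from the allylation to a ketone reduction. Uncatalysed allylboration in toluene at rt gives the C8-epimeric alcohols F4, and Dess–Martin periodinane oxidises them to the ketone {(5R)-4-[(4R)-4-(tert-butyldimethylsilyloxy)-3-methylenehex-5-enoyl]-5-[(Z)-2-iodoprop-1-enyl]-2-oxo-2,5-dihydrofuran-3-yl}methyl acetate F5. Corey–Bakshi–Shibata reduction with the (R)-methyl oxazaborolidine and catecholborane at −78 °C, the lactone carbon acting as the large group, should give the 8S alcohol, returning to the route at 21.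

Further compounds
F1 | step 15 | {(5R)-4-[(1S,4R)-1-acetoxy-4-(tert-butyldimethylsilyloxy)-6-hydroxy-3-methylenehexyl]-5-[(Z)-2-iodoprop-1-enyl]-2-oxo-2,5-dihydrofuran-3-yl}methyl acetate | CC(=O)OCC1=C([C@@H](OC(C)=O)CC(=C)[C@H](O[Si](C)(C)C(C)(C)C)CCO)[C@@H](/C=C(/C)I)OC1=O
F2 | step 15 | {(5R)-4-[(1S,4R)-1-acetoxy-4-(tert-butyldimethylsilyloxy)-6-iodo-3-methylenehexyl]-5-[(Z)-2-iodoprop-1-enyl]-2-oxo-2,5-dihydrofuran-3-yl}methyl acetate | CC(=O)OCC1=C([C@@H](OC(C)=O)CC(=C)[C@H](O[Si](C)(C)C(C)(C)C)CCI)[C@@H](/C=C(/C)I)OC1=O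
F3 | step 4 | (5R)-5-[(Z)-2-iodoprop-1-enyl]-3-{[(triisopropylsilyl)oxy]methyl}-4-vinylfuran-2(5H)-one | CC(C)[Si](OCC1=C(C=C)[C@@H](/C=C(/C)I)OC1=O)(C(C)C)C(C)C
F4 | step 13 | C8-epimeric mixture of {(5R)-4-[(4R)-4-(tert-butyldimethylsilyloxy)-1-hydroxy-3-methylenehex-5-enyl]-5-[(Z)-2-iodoprop-1-enyl]-2-oxo-2,5-dihydrofuran-3-yl}methyl acetate | CC(=O)OCC1=C(C(O)CC(=C)[C@H](O[Si](C)(C)C(C)(C)C)C=C)[C@@H](/C=C(/C)I)OC1=O
F5 | step 13 | {(5R)-4-[(4R)-4-(tert-butyldimethylsilyloxy)-3-methylenehex-5-enoyl]-5-[(Z)-2-iodoprop-1-enyl]-2-oxo-2,5-dihydrofuran-3-yl}methyl acetate | CC(=O)OCC1=C(C(=O)CC(=C)[C@H](O[Si](C)(C)C(C)(C)C)C=C)[C@@H](/C=C(/C)I)OC1=O
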